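**Retrosynthetic overview**
- The eight-membered ring (C2, C3, C4, C7, C9, C18, C19, C20) is closed last at C19–C20 by Claisen condensation of the γ-lactone enolate onto a side-chain lactone. The chain is attached before that at C7–C4 (Nozaki–Hiyama–Kishi), and C4–OH is set by directed epoxidation.
- C27–OH is delivered from C13–OH through a silicon tether; C13–OH comes from a C13–B bond.
- The strategy rests on the 2-oxabicyclo[2.2.2]octane (bridgeheads C15 and C25; bridges O17–C18, C12–C13, C26–C27), whose C18–C25 edge is shared with the cyclopentane (C9, C10, C12) and the γ-lactone (C19, C22, O24). It is the Diels–Alder adduct of a lactone-fused 2H-pyran (diene C25=C26–C27=C15) with an E-alkenyl boronate (C12=C13) tethered through C9–C10. The pyran is the valence isomer of a Z-dienone enol lactone (bond O17–C18).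
- The dienone enol lactone comes from a 2,3-dimethyl-5-alkylfuran (singlet oxygen, then enol lactonisation of the γ-keto acid). C9 and C10 come from an anti-selective Michael addition of the dianion of ethyl (R)-3-hydroxypent-4-enoate to a furylacrylate; boron comes from cross-metathesis.
- Ring order: furan (masked C15–C27–C26–C25), γ-lactone (step 10), then pyran, cyclopentane and cyclohexene together (step 11), then the eight-membered ring (step 25).

Key step: step 11

Remark: atoms are labelled C1 to O29 in the order of the heavy atoms of the target SMILES; 10–18 are carried as both epimers at C18, which becomes sp2 in 19.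
Remark: 19 should equilibrate with its valence isomer 20 already near room temperature, so it is prepared cold and used at once.

**Step 1**
Reactants: 1 4,5-dimethylfuran-2-carbaldehyde; 2 tert-butyl (triphenylphosphoranylidene)acetate
Product: 3 tert-butyl (2E)-3-(4,5-dimethylfuran-2-yl)prop-2-enoate
Conditions: PhMe, 80 °C
Reagents that add atoms: none
Why: Wittig olefination with a stabilised ylide, which should give the E-enoate.

**Step 2**
Reactants: 4 ethyl acetate; 5 acrolein
Product: 7 rac-ethyl 3-hydroxypent-4-enoate, via lithium ester enolate 6 (not isolated)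
Conditions: LDA, THF, −78 °C; then 5; aq. NH4Cl
Reagents that add atoms: none
Why: Aldol addition of the lithium ester enolate to the aldehyde carbonyl (1,2-addition at −78 °C); the carbinol centre is racemic at this point.

**Step 3**
Reactants: 7 rac-ethyl 3-hydroxypent-4-enoate
Product: 8 ethyl (3R)-3-hydroxypent-4-enoate
Conditions: Amano lipase PS, vinyl acetate, MTBE, 30 °C, to about 52 % conversion; chromatography
Reagents that add atoms: none
Why: Lipase-catalysed kinetic resolution by transesterification; by the Kazlauskas rule (CH2CO2Et large, vinyl medium) the (S)-alcohol should be acetylated and the (R)-alcohol recovered, which fixes C10.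

**Step 4**
Reactants: 8 ethyl (3R)-3-hydroxypent-4-enoate; 3 tert-butyl (2E)-3-(4,5-dimethylfuran-2-yl)prop-2-enoate
Product: 10 ethyl (2S,3S)-2-[3-tert-butoxy-1-(4,5-dimethylfuran-2-yl)-3-oxopropyl]-3-hydroxypent-4-enoate, via dilithium dianion 9 (not isolated)
Conditions: LDA (2.2 equiv), THF, −78 to −20 °C; then 3, −78 to −40 °C; AcOH
Reagents that add atoms: none
Why: Fráter–Seebach-type Michael addition of the chelated β-alkoxide enolate to the β-furyl enoate; the acceptor should enter anti to the vinyl group on the lithium chelate, which sets C9 (2,3-anti), while C18 forms as both epimers and is flattened later.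

**Step 5**
Reactants: 10 anti Michael adduct
Product: 11 tert-butyl (4R,5S)-3-(4,5-dimethylfuran-2-yl)-5-hydroxy-4-(hydroxymethyl)hept-6-enoate
Conditions: LiBH4, THF, MeOH (1 equiv), 0 °C to rt
Reagents that add atoms: none
Why: Hydroxyl-assisted borohydride reduction of the ethyl ester to the primary alcohol (C7); the tert-butyl ester should not be reduced under these conditions.

**Step 6**
Reactants: 11 diol
Product: 12 bis-TBS ether of 11
Conditions: TBSCl, imidazole, DMAP (cat.), DMF, 40 °C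
Reagents that add atoms: tert-butyldimethylsilyl chloride, CC(C)(C)[Si](C)(C)Cl
Why: Silyl ether formation at both hydroxyl groups; no stereocentre is touched.

**Step 7**
Reactants: 12 bis-TBS ether; 13 vinylboronic acid pinacol ester
Product: 14 tert-butyl (4R,5S,6E)-5-(TBS-oxy)-4-(TBS-oxymethyl)-3-(4,5-dimethylfuran-2-yl)-7-(pinacolboryl)hept-6-enoate
Conditions: Hoveyda–Grubbs II (5 mol %), 13 (4 equiv), CH2Cl2, 40 °C
Reagents that add atoms: none
Why: Olefin cross-metathesis of the allylic silyl ether with vinyl-Bpin, which should give the E-alkenyl boronate; furan and ester are inert to the ruthenium carbene.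

**Step 8**
Reactants: 14 E-alkenyl boronate tert-butyl ester
Product: 16 (4R,5S,6E)-5-(TBS-oxy)-4-(TBS-oxymethyl)-3-(4,5-dimethylfuran-2-yl)-7-(pinacolboryl)hept-6-enoic acid, via trimethylsilyl ester 15 (not isolated)
Conditions: TMSOTf, 2,6-lutidine, CH2Cl2, 0 °C to rt; then pH 5 buffer
Reagents that add atoms: none
Why: Silyl-triflate-mediated cleavage of the tert-butyl ester (loss of isobutene) and hydrolysis of the silyl ester on work-up, under buffered conditions that should spare the furan, both TBS ethers and the boronate.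

**Step 9**
Reactants: 16 furyl carboxylic acid
Product: 18 (4R,5S,6E)-5-(TBS-oxy)-4-(TBS-oxymethyl)-3-[(2Z)-3-methyl-4-oxopent-2-enoyl]-7-(pinacolboryl)hept-6-enoic acid, via furan endoperoxide 17 (not isolated)
Conditions: O2, tetraphenylporphyrin (cat.), visible light, CH2Cl2, −78 °C; then Me2S, −78 °C to rt
Reagents that add atoms: oxygen, O=O
Why: [4+2] addition of singlet oxygen to the electron-rich trisubstituted furan and reduction of the endoperoxide unveil the cis-enedione, whose Z geometry is inherited from the ring; the electron-poor alkenyl boronate should not react with singlet oxygen.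

**Step 10**
Reactants: 18 Z-enedione keto acid
Product: 19 4-[(2R,3S,4E)-1,3-bis(TBS-oxy)-5-(pinacolboryl)pent-4-en-2-yl]-5-[(1Z)-2-methyl-3-oxobut-1-en-1-yl]furan-2(3H)-one
Conditions: (CF3CO)2O, 2,6-lutidine, CH2Cl2, −40 to 0 °C
Reagents that add atoms: none
Why: Enol lactonisation (cyclodehydration) of the γ-keto acid through its mixed anhydride: the C25 carbonyl oxygen closes the five-membered acyloxy oxocarbenium ion, and loss of C18–H, the only β-hydrogen, gives the tetrasubstituted enol lactone; the C15 ketone is too remote to compete.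

**Step 11**
Reactants: 19 Z-dienone enol lactone
Product: 21 boryl 2-oxabicyclo[2.2.2]octene propellane lactone, via lactone-fused 2H-pyran 20 (not isolated)
Conditions: PhMe (0.01 M), BHT (cat.), 100 °C, dark, base-washed glass
Reagents that add atoms: none
Why: On heating, the 1-oxatriene O17=C15–C27=C26–C25=C18 of 19 (central double bond Z) should close by a thermally allowed disrotatory oxa-6π electrocyclisation (pyran ring, bond O17–C18); the lactone-fused 2H-pyran 20 forms reversibly as both C18 epimers, and its diene C25=C26–C27=C15 is then trapped irreversibly by the tethered E-alkenyl boronate in a suprafacial intramolecular [4+2] that closes the cyclopentane (bond C12–C25, over the two-atom tether C9–C10) and the cyclohexene of the oxabicyclo[2.2.2]octene (bond C13–C15). The closest known reaction type is the oxa-6π electrocyclisation/intramolecular Diels–Alder cascade of cis-dienones, and the tether topology is that of intramolecular cycloadditions of masked o-benzoquinones, where a two-atom tether on the sp3 carbon next to the diene gives the same fused cyclopentane. C18 is set by the choice of pyran epimer, C25 and C15 by addition to the diene face that carries C9 (the lactone methylene C19 occupies the other face), and C12 and C13 by suprafacial addition of the E-alkene, which places boron trans to C10 and therefore over the C26=C27 bridge. The one selectivity not fixed by geometry is the choice between the two pyran epimers: in the array leading to 21 the C10 silyloxy group lies anti to the forming C12–C25 bond on the open exo side, whereas in the other array it is pressed against the lactone oxygen O24 and eclipses C12–H, so C10 is expected to decide; the CH2OTBS group on C9 is a weaker, opposing influence (it lies beside C19 in the productive array). Regiochemistry and the endo/exo sense cannot vary because the tether only reaches C25.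

**Step 12**
Reactants: 21 boryl propellane lactone
Product: 22 C13 alcohol
Conditions: NaBO3·4H2O, THF/H2O, rt
Reagents that add atoms: sodium perborate, O=BO[O-].[Na+]
Why: Oxidation of the secondary alkyl boronate (1,2-shift from boron to oxygen), which replaces boron by hydroxyl with retention at C13.

**Step 13**
Reactants: 22 C13 alcohol
Product: 24 oxasilolane (O14–SiMe2–C27), via dimethylsilyl ether 23 (not isolated)
Conditions: Me2SiHCl, Et3N, CH2Cl2, 0 °C; then Karstedt catalyst (2 mol % Pt), PhMe, 60 °C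
Reagents that add atoms: chlorodimethylsilane, C[SiH](C)Cl
Why: Tamao-type silicon-tethered intramolecular hydrosilylation of the homoallylic silyl ether: the tether on O14 can only reach C27, and only from the face of the C26=C27 bridge that looks at C13, so Si–C27 and H–C26 add syn on that face and set C27; an anti addition or a backside opening at C26 is avoided because that face of C26 is shielded by the C19 methylene, and hydride reagents would attack the lactone.

**Step 14**
Reactants: 24 oxasilolane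
Product: 25 syn-1,3-diol (C13–OH and C27–OH)
Conditions: 30 % H2O2, KHCO3, KF, THF/MeOH, 40 °C
Reagents that add atoms: hydrogen peroxide, OO
Why: Tamao–Fleming oxidation of the C–Si bond of the alkoxysilane, which should give the tertiary C27 alcohol with retention.

**Step 15**
Reactants: 25 syn-1,3-diol
Product: 26 di-tert-butylsilylene of the C13/C27 diol
Conditions: t-Bu2Si(OTf)2, 2,6-lutidine, CH2Cl2, 0 °C to rt
Reagents that add atoms: di-tert-butylsilyl bis(trifluoromethanesulfonate), CC(C)(C)[Si](OS(=O)(=O)C(F)(F)F)(OS(=O)(=O)C(F)(F)F)C(C)(C)C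
Why: Protection of the syn-1,3-diol as a six-membered cyclic silylene, stable to the later acidic, oxidative and basic steps.

**Step 16**
Reactants: 26 silylene bis-TBS ether
Product: 27 primary alcohol (C7–OH)
Conditions: CSA (cat.), MeOH/CH2Cl2, 0 °C
Reagents that add atoms: none
Why: Acid-catalysed methanolysis of the primary TBS ether, which should be much faster than cleavage of the hindered secondary TBS ether and of the silylene.

**Step 17**
Reactants: 27 primary alcohol
Product: 28 C7 aldehyde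
Conditions: Dess–Martin periodinane, NaHCO3, CH2Cl2, rt
Reagents that add atoms: none
Why: Dess–Martin oxidation under buffered, non-epimerising conditions; the aldehyde is used at once to protect C9.

**Step 18**
Reactants: 29 (4R)-4-benzyl-3-propanoyl-1,3-oxazolidin-2-one; 30 2,3-dibromopropene
Product: 32 (4R)-4-benzyl-3-[(2S)-4-bromo-2-methylpent-4-enoyl]-1,3-oxazolidin-2-one, via sodium Z-enolate 31 (not isolated)
Conditions: NaHMDS, THF, −78 °C; then 30, −78 to −40 °C
Reagents that add atoms: none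
Why: Evans asymmetric alkylation: the chelated Z-enolate is alkylated by the allylic bromide on the face opposite the benzyl group, which sets C2 as S.

**Step 19**
Reactants: 32 alkylated imide
Product: 33 methyl (2S)-4-bromo-2-methylpent-4-enoate
Conditions: MeMgBr, MeOH, 0 °C
Reagents that add atoms: bromomagnesium methoxide, CO[Mg]Br
Why: Transesterification of the N-acyl oxazolidinone with magnesium methoxide, which releases the auxiliary without epimerising C2.

**Step 20**
Reactants: 28 C7 aldehyde; 33 methyl (2S)-4-bromo-2-methylpent-4-enoate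
Product: 34 (7S)-allylic alcohol carrying the C4 methylene ester chain
Conditions: CrCl2 (6 equiv), NiCl2 (2 mol %), 33 (3 equiv), DMF/THF, rt
Reagents that add atoms: none
Why: Nozaki–Hiyama–Kishi coupling of the 2-bromoalkene with the aldehyde, chemoselective over lactone and ester; Felkin–Anh addition anti to the quaternary C18 on C9 is expected to give the (7S) alcohol, a temporary stereocentre that relays to C4.

**Step 21**
Reactants: 34 (7S)-allylic alcohol
Product: 35 erythro epoxy alcohol (C4–O–C5 epoxide)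
Conditions: VO(acac)2 (5 mol %), t-BuOOH, CH2Cl2, 0 °C to rt
Reagents that add atoms: tert-butyl hydroperoxide, CC(C)(C)OO
Why: Vanadium-catalysed hydroxyl-directed epoxidation of the 2-substituted allylic alcohol; A(1,2) strain should make the erythro isomer dominant, which sets the C4–O bond with the configuration of the target.

**Step 22**
Reactants: 35 erythro epoxy alcohol
Product: 36 iodohydrin (C4–OH and C5–I)
Conditions: LiI, AcOH, THF, rt
Reagents that add atoms: lithium iodide, [Li+].[I-]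
Why: SN2 opening of the 2,2-disubstituted epoxide by iodide at the primary carbon C5, which leaves the C4–O bond and its configuration untouched and avoids Lewis-acid semipinacol shifts.

**Step 23**
Reactants: 36 iodohydrin
Product: 38 side-chain γ-lactone (C4–O–C20) with free C7–OH, via hydroxy ester 37 (not isolated)
Conditions: Bu3SnH, AIBN, PhMe, 80 °C; then PPTS (cat.), PhMe, 80 °C
Reagents that add atoms: none
Why: Radical deiodination turns C5 into the methyl group, and acid-catalysed lactonisation of the tertiary γ-hydroxy ester gives the five-membered lactone, which masks C4–OH and activates C20.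

**Step 24**
Reactants: 38 side-chain γ-lactone alcohol
Product: 39 C7 triethylsilyl ether
Conditions: TESOTf, 2,6-lutidine, CH2Cl2, −78 °C
Reagents that add atoms: triethylsilyl trifluoromethanesulfonate, CC[Si](CC)(CC)OS(=O)(=O)C(F)(F)F
Why: Silylation of the remaining secondary alcohol so that no alkoxide can attack either lactone in the next step.

**Step 25**
Reactants: 39 C7 triethylsilyl ether
Product: 41 eight-membered β-keto lactone enol with C7–OH and C4–OH, via cyclised triethylsilyl ether 40 (not isolated)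
Conditions: LiHMDS (2.5 equiv), THF (0.005 M), −78 to 0 °C; then 1 M HCl, THF, 0 °C
Reagents that add atoms: none
Why: Intramolecular Claisen (Dieckmann-type) condensation: the enolate of the core lactone (C19) attacks the side-chain lactone carbonyl C20, which the small ring holds close to C4; the C4 alkoxide is expelled and the product is trapped as its β-keto lactone enolate, and the acidic work-up removes the TES group.

**Step 26**
Reactants: 41 ring alcohol
Product: 42 C7 ketone (target protected at O11 and as the C13/C27 silylene)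
Conditions: Dess–Martin periodinane, pyridine, CH2Cl2, 0 °C to rt
Reagents that add atoms: none
Why: Dess–Martin oxidation of the secondary C7 alcohol; the tertiary C4 alcohol and the hydrogen-bonded enol should not be oxidised.

**Step 27**
Reactants: 42 protected target
Product: 43 target CNP0073514.1
Conditions: HF·pyridine, THF, 0 °C to rt
Reagents that add atoms: none
Why: Fluoride cleavage of the TBS ether and of the silylene under buffered acidic conditions, which should avoid retro-aldol opening of the β-hydroxy ketone.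

**Compound list**

1 | 4,5-dimethylfuran-2-carbaldehyde | Cc1oc(C=O)cc1C | starting material
2 | tert-butyl (triphenylphosphoranylidene)acetate | CC(C)(C)OC(=O)C=P(c1ccccc1)(c1ccccc1)c1ccccc1 | starting material
3 | tert-butyl (2E)-3-(4,5-dimethylfuran-2-yl)prop-2-enoate | Cc1oc(/C=C/C(=O)OC(C)(C)C)cc1C | intermediate
4 | ethyl acetate | CCOC(C)=O | starting material
5 | acrolein | C=CC=O | starting material
6 | lithium enolate of ethyl acetate | C=C([O-])OCC.[Li+] | intermediate
7 | rac-ethyl 3-hydroxypent-4-enoate | CCOC(=O)CC(O)C=C | intermediate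
8 | ethyl (3R)-3-hydroxypent-4-enoate | CCOC(=O)C[C@@H](O)C=C | intermediate
9 | dilithium alkoxide enolate of 8 | CCOC([O-])=C[C@@H]([O-])C=C.[Li+].[Li+] | intermediate
10 | ethyl (2S,3S)-2-[3-tert-butoxy-1-(4,5-dimethylfuran-2-yl)-3-oxopropyl]-3-hydroxypent-4-enoate (both epimers at C18) | Cc1oc(C(CC(=O)OC(C)(C)C)[C@H](C(=O)OCC)[C@@H](O)C=C)cc1C | intermediate
11 | tert-butyl (4R,5S)-3-(4,5-dimethylfuran-2-yl)-5-hydroxy-4-(hydroxymethyl)hept-6-enoate (both epimers at C3 = C18) | Cc1oc(C(CC(=O)OC(C)(C)C)[C@H](CO)[C@@H](O)C=C)cc1C | intermediate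
12 | tert-butyl (4R,5S)-5-[(tert-butyldimethylsilyl)oxy]-4-{[(tert-butyldimethylsilyl)oxy]methyl}-3-(4,5-dimethylfuran-2-yl)hept-6-enoate | Cc1oc(C(CC(=O)OC(C)(C)C)[C@H](CO[Si](C)(C)C(C)(C)C)[C@@H](O[Si](C)(C)C(C)(C)C)C=C)cc1C | intermediate
13 | vinylboronic acid pinacol ester | C=CB1OC(C)(C)C(C)(C)O1 | starting material
14 | tert-butyl (4R,5S,6E)-5-(TBS-oxy)-4-(TBS-oxymethyl)-3-(4,5-dimethylfuran-2-yl)-7-(4,4,5,5-tetramethyl-1,3,2-dioxaborolan-2-yl)hept-6-enoate | Cc1oc(C(CC(=O)OC(C)(C)C)[C@H](CO[Si](C)(C)C(C)(C)C)[C@@H](O[Si](C)(C)C(C)(C)C)/C=C/B2OC(C)(C)C(C)(C)O2)cc1C | intermediate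
15 | trimethylsilyl ester of acid 16 | Cc1oc(C(CC(=O)O[Si](C)(C)C)[C@H](CO[Si](C)(C)C(C)(C)C)[C@@H](O[Si](C)(C)C(C)(C)C)/C=C/B2OC(C)(C)C(C)(C)O2)cc1C | intermediate
16 | (4R,5S,6E)-5-(TBS-oxy)-4-(TBS-oxymethyl)-3-(4,5-dimethylfuran-2-yl)-7-(pinacolboryl)hept-6-enoic acid | Cc1oc(C(CC(=O)O)[C@H](CO[Si](C)(C)C(C)(C)C)[C@@H](O[Si](C)(C)C(C)(C)C)/C=C/B2OC(C)(C)C(C)(C)O2)cc1C | intermediate
17 | furan 2,5-endoperoxide of 16 (2,3,7-trioxabicyclo[2.2.1]hept-5-ene) | CC12OOC(O1)(C=C2C)C(CC(=O)O)[C@H](CO[Si](C)(C)C(C)(C)C)[C@@H](O[Si](C)(C)C(C)(C)C)/C=C/B3OC(C)(C)C(C)(C)O3 | intermediate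
18 | (4R,5S,6E)-5-(TBS-oxy)-4-(TBS-oxymethyl)-3-[(2Z)-3-methyl-4-oxopent-2-enoyl]-7-(pinacolboryl)hept-6-enoic acid | CC(=O)/C(C)=C\C(=O)C(CC(=O)O)[C@H](CO[Si](C)(C)C(C)(C)C)[C@@H](O[Si](C)(C)C(C)(C)C)/C=C/B1OC(C)(C)C(C)(C)O1 | intermediate
19 | Z-dienone enol lactone: 4-[(2R,3S,4E)-1,3-bis(TBS-oxy)-5-(pinacolboryl)pent-4-en-2-yl]-5-[(1Z)-2-methyl-3-oxobut-1-en-1-yl]furan-2(3H)-one | CC(=O)/C(C)=C\C1=C([C@H](CO[Si](C)(C)C(C)(C)C)[C@@H](O[Si](C)(C)C(C)(C)C)/C=C/B3OC(C)(C)C(C)(C)O3)CC(=O)O1 | intermediate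
20 | lactone-fused 2H-pyran (valence isomer of 19; C18 epimer that leads to 21, C18 S) | CC1=C(C)C=C2OC(=O)C[C@]2(O1)[C@H](CO[Si](C)(C)C(C)(C)C)[C@@H](O[Si](C)(C)C(C)(C)C)/C=C/B3OC(C)(C)C(C)(C)O3 | intermediate
21 | Diels–Alder adduct: 2-oxabicyclo[2.2.2]octene propellane γ-lactone, Bpin on C13 on the side of the C26=C27 bridge, OTBS on C10 and on C7; C9, C10, C12, C13, C15, C18, C25 as in the target | C(O[Si](C)(C)C(C)(C)C)[C@@H]2[C@@H](O[Si](C)(C)C(C)(C)C)[C@H]3[C@H](B6OC(C)(C)C(C)(C)O6)[C@@]4(C)O[C@@]25CC(=O)O[C@@]35C=C4C | intermediate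
22 | C13 alcohol of 21 (retention at C13) | C(O[Si](C)(C)C(C)(C)C)[C@@H]2[C@@H](O[Si](C)(C)C(C)(C)C)[C@H]3[C@H](O)[C@@]4(C)O[C@@]25CC(=O)O[C@@]35C=C4C | intermediate
23 | dimethylsilyl ether of 22 (C13–O–SiHMe2) | C(O[Si](C)(C)C(C)(C)C)[C@@H]2[C@@H](O[Si](C)(C)C(C)(C)C)[C@H]3[C@H](O[SiH](C)C)[C@@]4(C)O[C@@]25CC(=O)O[C@@]35C=C4C | intermediate
24 | oxasilolane: O14–SiMe2–C27 ring, C26 is CH2, silicon on the C27 face toward C13 | C(O[Si](C)(C)C(C)(C)C)[C@@H]2[C@@H](O[Si](C)(C)C(C)(C)C)[C@H]3[C@H](O6)[C@@]4(C)O[C@@]25CC(=O)O[C@@]35C[C@@]4(C)[Si]6(C)C | intermediate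
25 | syn-1,3-diol (C13–OH, C27–OH; C27 as in the target) | C(O[Si](C)(C)C(C)(C)C)[C@@H]2[C@@H](O[Si](C)(C)C(C)(C)C)[C@H]3[C@H](O)[C@@]4(C)O[C@@]25CC(=O)O[C@@]35C[C@@]4(C)O | intermediate
26 | di-tert-butylsilylene of 25 (O14–Si(t-Bu)2–O29) | C(O[Si](C)(C)C(C)(C)C)[C@@H]2[C@@H](O[Si](C)(C)C(C)(C)C)[C@H]3[C@H](O6)[C@@]4(C)O[C@@]25CC(=O)O[C@@]35C[C@@]4(C)O[Si]6(C(C)(C)C)C(C)(C)C | intermediate
27 | primary alcohol (C7–OH) of 26 | OC[C@@H]2[C@@H](O[Si](C)(C)C(C)(C)C)[C@H]3[C@H](O6)[C@@]4(C)O[C@@]25CC(=O)O[C@@]35C[C@@]4(C)O[Si]6(C(C)(C)C)C(C)(C)C | intermediate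
28 | C7 aldehyde | O=C[C@@H]2[C@@H](O[Si](C)(C)C(C)(C)C)[C@H]3[C@H](O6)[C@@]4(C)O[C@@]25CC(=O)O[C@@]35C[C@@]4(C)O[Si]6(C(C)(C)C)C(C)(C)C | intermediate
29 | (4R)-4-benzyl-3-propanoyl-1,3-oxazolidin-2-one | CCC(=O)N1[C@H](Cc2ccccc2)COC1=O | starting material
30 | 2,3-dibromopropene | C=C(Br)CBr | starting material
31 | sodium Z-enolate of 29 | C/C=C(\[O-])N1[C@H](Cc2ccccc2)COC1=O.[Na+] | intermediate
32 | (4R)-4-benzyl-3-[(2S)-4-bromo-2-methylpent-4-enoyl]-1,3-oxazolidin-2-one | C[C@H](C(=O)N1[C@H](Cc2ccccc2)COC1=O)CC(Br)=C | intermediate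
33 | methyl (2S)-4-bromo-2-methylpent-4-enoate | C[C@H](C(=O)OC)CC(Br)=C | intermediate
34 | allylic alcohol: C9–C7H(OH)–C4(=CH2)–C3H2–C2H(CH3)–CO2Me, C7 S, C2 S | C[C@H](C(=O)OC)CC(=C)[C@@H](O)[C@@H]2[C@@H](O[Si](C)(C)C(C)(C)C)[C@H]3[C@H](O6)[C@@]4(C)O[C@@]25CC(=O)O[C@@]35C[C@@]4(C)O[Si]6(C(C)(C)C)C(C)(C)C | intermediate
35 | erythro epoxy alcohol (C4–O–C5H2 epoxide, C4 R, C7 S) | C[C@H](C(=O)OC)C[C@@]1(CO1)[C@@H](O)[C@@H]2[C@@H](O[Si](C)(C)C(C)(C)C)[C@H]3[C@H](O6)[C@@]4(C)O[C@@]25CC(=O)O[C@@]35C[C@@]4(C)O[Si]6(C(C)(C)C)C(C)(C)C | intermediate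
36 | iodohydrin: C4(OH)(CH2I), C4–O as in the target | C[C@H](C(=O)OC)C[C@](CI)(O)[C@@H](O)[C@@H]2[C@@H](O[Si](C)(C)C(C)(C)C)[C@H]3[C@H](O6)[C@@]4(C)O[C@@]25CC(=O)O[C@@]35C[C@@]4(C)O[Si]6(C(C)(C)C)C(C)(C)C | intermediate
37 | dihydroxy methyl ester: C4(OH)(CH3), C7–OH | C[C@H](C(=O)OC)C[C@](C)(O)[C@@H](O)[C@@H]2[C@@H](O[Si](C)(C)C(C)(C)C)[C@H]3[C@H](O6)[C@@]4(C)O[C@@]25CC(=O)O[C@@]35C[C@@]4(C)O[Si]6(C(C)(C)C)C(C)(C)C | intermediate
38 | side-chain γ-lactone (C4–O–C20=O; C2 S, C4 S), C7–OH free | C[C@H]1C[C@](C)(OC1=O)[C@@H](O)[C@@H]2[C@@H](O[Si](C)(C)C(C)(C)C)[C@H]3[C@H](O6)[C@@]4(C)O[C@@]25CC(=O)O[C@@]35C[C@@]4(C)O[Si]6(C(C)(C)C)C(C)(C)C | intermediate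
39 | C7 triethylsilyl ether of 38 | C[C@H]1C[C@](C)(OC1=O)[C@@H](O[Si](CC)(CC)CC)[C@@H]2[C@@H](O[Si](C)(C)C(C)(C)C)[C@H]3[C@H](O6)[C@@]4(C)O[C@@]25CC(=O)O[C@@]35C[C@@]4(C)O[Si]6(C(C)(C)C)C(C)(C)C | intermediate
40 | cyclised eight-membered β-keto lactone enol, C7–OTES, C4–OH | C[C@H]1C[C@](C)(O)[C@@H](O[Si](CC)(CC)CC)[C@@H]2[C@@H](O[Si](C)(C)C(C)(C)C)[C@H]3[C@H](O6)[C@@]4(C)O[C@@]25/C(=C\1O)C(=O)O[C@@]35C[C@@]4(C)O[Si]6(C(C)(C)C)C(C)(C)C | intermediate
41 | eight-membered β-keto lactone enol, C7–OH, C4–OH | C[C@H]1C[C@](C)(O)[C@@H](O)[C@@H]2[C@@H](O[Si](C)(C)C(C)(C)C)[C@H]3[C@H](O6)[C@@]4(C)O[C@@]25/C(=C\1O)C(=O)O[C@@]35C[C@@]4(C)O[Si]6(C(C)(C)C)C(C)(C)C | intermediate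
42 | C7 ketone: target with C10–OTBS and the C13/C27 di-tert-butylsilylene | C[C@H]1C[C@](C)(O)C(=O)[C@@H]2[C@@H](O[Si](C)(C)C(C)(C)C)[C@H]3[C@H](O6)[C@@]4(C)O[C@@]25/C(=C\1O)C(=O)O[C@@]35C[C@@]4(C)O[Si]6(C(C)(C)C)C(C)(C)C | intermediate
43 | CNP0073514.1 | C[C@H]1C[C@](C)(O)C(=O)[C@@H]2[C@@H](O)[C@H]3[C@H](O)[C@@]4(C)O[C@@]25/C(=C\1O)C(=O)O[C@@]35C[C@@]4(C)O | target

**Step count**
Total: 27 steps. Longest linear sequence: 24 steps (steps 2–17 and 20–27, from ethyl acetate and acrolein).

**Steps most likely to fail**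

1. Step 11. The two pyran epimers may be trapped with poor discrimination, because the C9 substituent and the C10 silyloxy group need not cooperate; a slow cycloaddition would also let proton shift to the conjugated butenolide compete. Fallback: add auxiliary control at boron (double stereodifferentiation) instead of relying on the tether alone. Dibutyl vinylboronate and threo-1,2-diphenylethane-1,2-diol give the chiral vinylboronate F1 (the diol is used as the enantiomer that proves to be the matched partner). Cross-metathesis of 12 with F1 gives the alkenyl boronate F2. The sequence of steps 8–11 then gives the trimethylsilyl ester F3, the acid F4, the endoperoxide F5, the keto acid F6 and the enol lactone F7. Heating leads through the pyran F8 to the adduct F9, and perborate oxidation of F9 returns to the route at 22.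

2. Step 25. Strain in the eight-membered transition state may slow the Claisen closure, so that intermolecular condensation, enolisation at C2 of the side-chain lactone or retro-Claisen cleavage takes over. Fallback: reverse the order of bond formation and close the ring at C7–C4. The lithium enolate F10 of 26 (LiHMDS, THF, −78 °C) is acylated with imide 32 to the β-keto lactone F11 (drawn as the keto form). Acidic methanolysis gives the primary alcohol F12 and Dess–Martin oxidation the aldehyde F13. Intramolecular Nozaki–Hiyama–Kishi reaction (CrCl2, cat. NiCl2, DMF, high dilution) gives the cyclic allylic alcohol F14, and oxidation gives the exocyclic enone F15. Mukaiyama-type hydration (Mn(dpm)3, PhSiH3, O2, i-PrOH; then P(OEt)3) returns to the route at 42; the C4 configuration then depends on the face selectivity of the ring.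

3. Step 13. The platinum hydride may fail to insert the hindered trisubstituted bridge alkene and to form the tertiary C27–Si bond, leaving alkene isomerisation or desilylation. Fallback: directed dihydroxylation followed by deoxygenation. OsO4·TMEDA (CH2Cl2, −78 °C) adds to 22 on the alkene face that looks at C13–OH and gives the osmate ester F16, which is cleaved (aq. Na2SO3) to the triol F17. The 1,3-diol is closed as the di-tert-butylsilylene F18. The remaining C26 alcohol is converted into the imidazolyl thiocarbonate F19 (1,1'-thiocarbonyldiimidazole, DMAP, PhMe, 80 °C) and removed by Barton–McCombie reduction (Bu3SnH, AIBN), which returns to the route at 26.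

**Further compounds**

F1 | step 11 | trans-4,5-diphenyl-2-vinyl-1,3,2-dioxaborolane (one enantiomer; configuration of the diol unit not encoded in the SMILES of F1–F9) | C=CB1OC(c2ccccc2)C(c2ccccc2)O1
F2 | step 11 | trans-diphenyldioxaborolane analogue of 14 | Cc1oc(C(CC(=O)OC(C)(C)C)[C@H](CO[Si](C)(C)C(C)(C)C)[C@@H](O[Si](C)(C)C(C)(C)C)/C=C/B2OC(c3ccccc3)C(c3ccccc3)O2)cc1C
F3 | step 11 | trans-diphenyldioxaborolane analogue of 15 | Cc1oc(C(CC(=O)O[Si](C)(C)C)[C@H](CO[Si](C)(C)C(C)(C)C)[C@@H](O[Si](C)(C)C(C)(C)C)/C=C/B2OC(c3ccccc3)C(c3ccccc3)O2)cc1C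
F4 | step 11 | trans-diphenyldioxaborolane analogue of 16 | Cc1oc(C(CC(=O)O)[C@H](CO[Si](C)(C)C(C)(C)C)[C@@H](O[Si](C)(C)C(C)(C)C)/C=C/B2OC(c3ccccc3)C(c3ccccc3)O2)cc1C
F5 | step 11 | trans-diphenyldioxaborolane analogue of 17 | CC12OOC(O1)(C=C2C)C(CC(=O)O)[C@H](CO[Si](C)(C)C(C)(C)C)[C@@H](O[Si](C)(C)C(C)(C)C)/C=C/B3OC(c4ccccc4)C(c4ccccc4)O3
F6 | step 11 | trans-diphenyldioxaborolane analogue of 18 | CC(=O)/C(C)=C\C(=O)C(CC(=O)O)[C@H](CO[Si](C)(C)C(C)(C)C)[C@@H](O[Si](C)(C)C(C)(C)C)/C=C/B1OC(c2ccccc2)C(c2ccccc2)O1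
F7 | step 11 | trans-diphenyldioxaborolane analogue of 19 | CC(=O)/C(C)=C\C1=C([C@H](CO[Si](C)(C)C(C)(C)C)[C@@H](O[Si](C)(C)C(C)(C)C)/C=C/B3OC(c4ccccc4)C(c4ccccc4)O3)CC(=O)O1
F8 | step 11 | trans-diphenyldioxaborolane analogue of 20 | CC1=C(C)C=C2OC(=O)C[C@]2(O1)[C@H](CO[Si](C)(C)C(C)(C)C)[C@@H](O[Si](C)(C)C(C)(C)C)/C=C/B3OC(c4ccccc4)C(c4ccccc4)O3
F9 | step 11 | trans-diphenyldioxaborolane analogue of 21 | C(O[Si](C)(C)C(C)(C)C)[C@@H]2[C@@H](O[Si](C)(C)C(C)(C)C)[C@H]3[C@H](B6OC(c7ccccc7)C(c7ccccc7)O6)[C@@]4(C)O[C@@]25CC(=O)O[C@@]35C=C4C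
F10 | step 25 | lithium enolate of lactone 26 | C(O[Si](C)(C)C(C)(C)C)[C@@H]2[C@@H](O[Si](C)(C)C(C)(C)C)[C@H]3[C@H](O6)[C@@]4(C)O[C@@]25C=C([O-])O[C@@]35C[C@@]4(C)O[Si]6(C(C)(C)C)C(C)(C)C.[Li+]
F11 | step 25 | C19-acylated lactone (keto form, C19 unassigned) with C7–OTBS | C(O[Si](C)(C)C(C)(C)C)[C@@H]2[C@@H](O[Si](C)(C)C(C)(C)C)[C@H]3[C@H](O6)[C@@]4(C)O[C@@]25C(C(=O)[C@@H](C)CC(Br)=C)C(=O)O[C@@]35C[C@@]4(C)O[Si]6(C(C)(C)C)C(C)(C)C
F12 | step 25 | primary alcohol of F11 | OC[C@@H]2[C@@H](O[Si](C)(C)C(C)(C)C)[C@H]3[C@H](O6)[C@@]4(C)O[C@@]25C(C(=O)[C@@H](C)CC(Br)=C)C(=O)O[C@@]35C[C@@]4(C)O[Si]6(C(C)(C)C)C(C)(C)C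
F13 | step 25 | aldehyde of F12 | O=C[C@@H]2[C@@H](O[Si](C)(C)C(C)(C)C)[C@H]3[C@H](O6)[C@@]4(C)O[C@@]25C(C(=O)[C@@H](C)CC(Br)=C)C(=O)O[C@@]35C[C@@]4(C)O[Si]6(C(C)(C)C)C(C)(C)C
F14 | step 25 | cyclic allylic alcohol (C7–OH, C4=CH2 in the eight-membered ring, C7 unassigned) | C[C@H]1CC(=C)C(O)[C@@H]2[C@@H](O[Si](C)(C)C(C)(C)C)[C@H]3[C@H](O6)[C@@]4(C)O[C@@]25/C(=C\1O)C(=O)O[C@@]35C[C@@]4(C)O[Si]6(C(C)(C)C)C(C)(C)C
F15 | step 25 | exocyclic enone (C7=O, C4=CH2) | C[C@H]1CC(=C)C(=O)[C@@H]2[C@@H](O[Si](C)(C)C(C)(C)C)[C@H]3[C@H](O6)[C@@]4(C)O[C@@]25/C(=C\1O)C(=O)O[C@@]35C[C@@]4(C)O[Si]6(C(C)(C)C)C(C)(C)C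
F16 | step 13 | osmate(VI) ester of the C26/C27 diol, TMEDA complex | C(O[Si](C)(C)C(C)(C)C)[C@@H]2[C@@H](O[Si](C)(C)C(C)(C)C)[C@H]3[C@H](O)[C@@]4(C)O[C@@]25CC(=O)O[C@@]35[C@@H](O7)[C@@]4(C)O[Os]7(=O)=O.CN(C)CCN(C)C
F17 | step 13 | triol (C13–OH, C26–OH, C27–OH, all on the face toward the C12–C13 bridge) | C(O[Si](C)(C)C(C)(C)C)[C@@H]2[C@@H](O[Si](C)(C)C(C)(C)C)[C@H]3[C@H](O)[C@@]4(C)O[C@@]25CC(=O)O[C@@]35[C@@H](O)[C@@]4(C)O
F18 | step 13 | C13/C27 di-tert-butylsilylene with free C26–OH | C(O[Si](C)(C)C(C)(C)C)[C@@H]2[C@@H](O[Si](C)(C)C(C)(C)C)[C@H]3[C@H](O6)[C@@]4(C)O[C@@]25CC(=O)O[C@@]35[C@@H](O)[C@@]4(C)O[Si]6(C(C)(C)C)C(C)(C)C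
F19 | step 13 | C26 O-(imidazol-1-ylthiocarbonyl) derivative of F18 | C(O[Si](C)(C)C(C)(C)C)[C@@H]2[C@@H](O[Si](C)(C)C(C)(C)C)[C@H]3[C@H](O6)[C@@]4(C)O[C@@]25CC(=O)O[C@@]35[C@@H](OC(=S)n7ccnc7)[C@@]4(C)O[Si]6(C(C)(C)C)C(C)(C)C
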